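**Retrosynthetic overview**

- The target is reached from the tetrabenzyl trans-dihydroflavonol 19 by C2–C3 dehydrogenation and hydrogenolysis; 19 comes from the 2'-O-MOM chalcone epoxide 17.
- The plan rests on one feature: the O1–C2 bond links the ring A phenol oxygen (on C8a) to the benzylic carbon that carries ring B, and the C3 hydroxyl is the oxygen of an α,β-epoxy ketone. Ring C is therefore closed by 6-endo epoxide opening and kept saturated until afterwards, so the aurone pathway of direct oxidative cyclisation of a 6'-alkoxychalcone is never entered.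
- 17 comes from Weitz–Scheffer epoxidation of chalcone 16, made by Claisen–Schmidt condensation of acetophenone 13 with O-benzylvanillin 15.
- 13 comes from (R)-2-(1-arylethyl)phloroglucinol 9 by Hoesch acetylation, 4,6-di-O-benzylation and 2-O-MOM protection. 9 comes from hydroxyl-directed asymmetric hydrogenation of the 1,1-diarylethene 8, which sets the only permanent stereocentre. 8 comes from lithiated tris-MOM phloroglucinol and O-benzylacetosyringone.
- Rings A and B are bought as phloroglucinol, acetosyringone and vanillin; ring C is the only ring formed (step 12) and is aromatised in step 13.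

Key step: step 12

Assumption: the side-chain centre on C8 is (R) (ring A outranks the dimethoxyaryl ring). The ligand antipode that delivers (R) in step 5 is fixed by a screen of both enantiomers. Compounds 17–19 are pairs of diastereomers at the transient ring C centres, and one of each pair is drawn.

**Route**

Step 1
Reactants: 1 phloroglucinol
Product: 2 1,3,5-tris(methoxymethoxy)benzene
Conditions: NaH, MOMCl, DMF, 0 °C to rt
Reagents that add atoms: chloromethyl methyl ether (MOMCl), COCCl
Why: Williamson-type O-alkylation of the phenoxides with a hard alkoxymethyl chloride, which favours O- over C-alkylation of phloroglucinol and installs three ortho-directing groups.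

Step 2
Reactants: 3 acetosyringone
Product: 4 1-[4-(benzyloxy)-3,5-dimethoxyphenyl]ethanone
Conditions: BnBr, K2CO3, DMF, 60 °C
Reagents that add atoms: benzyl bromide, BrCc1ccccc1
Why: Williamson etherification of the phenol, which must be masked before an organolithium is added to the ketone.

Step 3
Reactants: 2 1,3,5-tris(methoxymethoxy)benzene; 4 1-[4-(benzyloxy)-3,5-dimethoxyphenyl]ethanone
Product: 6 racemic 1-[4-(benzyloxy)-3,5-dimethoxyphenyl]-1-[2,4,6-tris(methoxymethoxy)phenyl]ethanol, via aryllithium 5 (not isolated)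
Conditions: n-BuLi, THF, 0 °C; then 4, −78 °C to 0 °C; H2O
Reagents that add atoms: none
Why: Directed ortho-metalation at a ring CH flanked by two OMOM groups (the three positions are equivalent) followed by 1,2-addition to the aryl methyl ketone; should enolisation of 4 compete, transmetalation with CeCl3 before the addition is the standard remedy, and the carbinol centre is removed in step 4.

Step 4
Reactants: 6 racemic 1-[4-(benzyloxy)-3,5-dimethoxyphenyl]-1-[2,4,6-tris(methoxymethoxy)phenyl]ethanol
Product: 8 2-{1-[4-(benzyloxy)-3,5-dimethoxyphenyl]ethenyl}benzene-1,3,5-triol, via tris-MOM diarylethene 7 (not isolated)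
Conditions: HCl (3 M aq), THF/i-PrOH, 45 °C, N2
Reagents that add atoms: none
Why: The tertiary, doubly benzylic carbinol ionises at once and loses a proton (E1 dehydration), then the three aryl MOM acetals are hydrolysed; the hindered secondary alcohol cosolvent cannot trap the cation as a stable ether and the benzyl ether is stable to dilute acid.

Step 5
Reactants: 8 2-{1-[4-(benzyloxy)-3,5-dimethoxyphenyl]ethenyl}benzene-1,3,5-triol
Product: 9 2-{(1R)-1-[4-(benzyloxy)-3,5-dimethoxyphenyl]ethyl}benzene-1,3,5-triol
Conditions: H2 (10 bar), [Rh(nbd)2]BF4 (2 mol %), Josiphos-type ferrocenyl bisphosphine (2.2 mol %), MeOH, rt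
Reagents that add atoms: none
Why: Hydroxyl-directed asymmetric hydrogenation of a 2'-hydroxy-1,1-diarylethene, in which an ortho hydroxyl of ring A (the two are interchangeable by rotation about the aryl–vinyl bond) binds the cationic rhodium bisphosphine and holds the twisted alkene in a chelate, so the chiral ligand decides which face receives hydrogen and sets the (R)-centre; the benzyl ether is inert to the homogeneous catalyst.

Step 6
Reactants: 9 2-{(1R)-1-[4-(benzyloxy)-3,5-dimethoxyphenyl]ethyl}benzene-1,3,5-triol
Product: 11 1-(3-{(1R)-1-[4-(benzyloxy)-3,5-dimethoxyphenyl]ethyl}-2,4,6-trihydroxyphenyl)ethanone, via ketiminium chloride 10 (not isolated)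
Conditions: MeCN, ZnCl2, HCl (g), Et2O, 0 °C; then H2O, 90 °C
Reagents that add atoms: acetonitrile, CC#N; water, O
Why: Hoesch acylation of the C-alkylphloroglucinol at one of its two equivalent ring CH positions, stopped at mono-acylation by the deactivating ketiminium group; at 0 °C the benzylic C–C bond should not ionise, because the 4-benzyloxy group twisted between two methoxy groups stabilises a benzylic cation only weakly, so the stereocentre is expected to be retained.

Step 7
Reactants: 11 1-(3-{(1R)-1-[4-(benzyloxy)-3,5-dimethoxyphenyl]ethyl}-2,4,6-trihydroxyphenyl)ethanone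
Product: 12 1-(4,6-bis(benzyloxy)-3-{(1R)-1-[4-(benzyloxy)-3,5-dimethoxyphenyl]ethyl}-2-hydroxyphenyl)ethanone
Conditions: BnBr (2.1 equiv), K2CO3, acetone, reflux
Reagents that add atoms: benzyl bromide, BrCc1ccccc1
Why: Williamson etherification in which the non-chelated 4-hydroxyl reacts first and, of the two hydroxyls next to the acetyl group, the one flanked by the bulky 1-arylethyl group stays hydrogen-bonded to the carbonyl and shielded, so the second benzyl group should go to the 6-hydroxyl, as in the partial alkylation of other 3-C-substituted phloroacetophenones.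

Step 8
Reactants: 12 1-(4,6-bis(benzyloxy)-3-{(1R)-1-[4-(benzyloxy)-3,5-dimethoxyphenyl]ethyl}-2-hydroxyphenyl)ethanone
Product: 13 1-(4,6-bis(benzyloxy)-3-{(1R)-1-[4-(benzyloxy)-3,5-dimethoxyphenyl]ethyl}-2-(methoxymethoxy)phenyl)ethanone
Conditions: NaH (1.2 equiv), MOMCl, DMF, 0 °C to rt
Reagents that add atoms: chloromethyl methyl ether (MOMCl), COCCl
Why: Irreversible deprotonation breaks the hydrogen bond of the chelated phenol (far more acidic than the acetyl CH3) and the sodium phenoxide is O-alkylated by the reactive alkoxymethyl chloride.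

Step 9
Reactants: 14 vanillin
Product: 15 4-(benzyloxy)-3-methoxybenzaldehyde
Conditions: BnBr, K2CO3, DMF, rt
Reagents that add atoms: benzyl bromide, BrCc1ccccc1
Why: Williamson etherification of the phenol, needed so that the aldehyde stays electrophilic under the basic condensation.

Step 10
Reactants: 13 1-(4,6-bis(benzyloxy)-3-{(1R)-1-[4-(benzyloxy)-3,5-dimethoxyphenyl]ethyl}-2-(methoxymethoxy)phenyl)ethanone; 15 4-(benzyloxy)-3-methoxybenzaldehyde
Product: 16 (E)-1-(4,6-bis(benzyloxy)-3-{(1R)-1-[4-(benzyloxy)-3,5-dimethoxyphenyl]ethyl}-2-(methoxymethoxy)phenyl)-3-[4-(benzyloxy)-3-methoxyphenyl]prop-2-en-1-one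
Conditions: KOH (50% aq), EtOH/THF, rt
Reagents that add atoms: none
Why: Claisen–Schmidt condensation of the methyl ketone enolate with a non-enolisable aldehyde, with E1cB loss of water giving the E-enone; the benzylic CH of the side chain is far too weakly acidic to epimerise.

Step 11
Reactants: 16 (E)-chalcone
Product: 17 (4,6-bis(benzyloxy)-3-{(1R)-1-[4-(benzyloxy)-3,5-dimethoxyphenyl]ethyl}-2-(methoxymethoxy)phenyl){trans-3-[4-(benzyloxy)-3-methoxyphenyl]oxiran-2-yl}methanone, (2R,3S)- and (2S,3R)-oxirane diastereomers
Conditions: H2O2 (30% aq), NaOH (2 M aq), MeOH/THF, 0 °C to rt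
Reagents that add atoms: hydrogen peroxide, OO
Why: Weitz–Scheffer nucleophilic epoxidation (conjugate addition of hydroperoxide, then ring closure of the enolate on O–O) gives the trans-epoxide from the E-enone; the remote side-chain centre exerts no useful control, and none is needed because both oxirane centres are erased in step 13, while the MOM group prevents the phenoxide-driven aurone pathway.

Step 12
Reactants: 17 2'-O-MOM trans-chalcone epoxide (both diastereomers)
Product: 19 trans-5,7-bis(benzyloxy)-2-[4-(benzyloxy)-3-methoxyphenyl]-8-{(1R)-1-[4-(benzyloxy)-3,5-dimethoxyphenyl]ethyl}-3-hydroxy-2,3-dihydro-4H-chromen-4-one, (2R,3R) and (2S,3S) diastereomers, via free 2'-phenol epoxide 18 (not isolated)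
Conditions: HCl (1.25 M in MeOH), THF, 50 °C
Reagents that add atoms: none
Why: Methanolic HCl cleaves the aryl MOM acetal of 17 to the free phenol 18, the same acid activates the epoxide, and the phenol oxygen attacks the benzylic epoxide carbon with inversion, forming O1–C2 and leaving the former epoxide oxygen as the C3 hydroxyl. The closest known reaction type is the acid-mediated cyclisation of 2'-O-protected chalcone epoxides to trans-dihydroflavonols. Ring C closes in the 6-endo-tet mode (attack at the distal epoxide carbon); the 5-exo attack at the carbon next to the carbonyl, which would lead into the benzofuranone and aurone series, is disfavoured because under acid the positive charge builds up on the carbon stabilised by the para-benzyloxy ring B. C2 is set by inversion of the trans-epoxide and C3 is carried over unchanged, so each epoxide diastereomer should give a 2,3-trans product under substrate control; both centres are removed in step 13, so the pair converges, and the side-chain centre on C8 is not ionisable under these conditions. The selectivity required is for the benzylic carbon over the α-carbon and for the phenol over methanol or chloride as nucleophile; the first is secured by cation stabilisation from ring B, the second by intramolecularity once the phenol is unmasked. Because the other oxygen ortho to the carbonyl stays benzylated, only the 8-substituted chromanone can form, and the benzyl ethers tolerate dilute methanolic HCl.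

Step 13
Reactants: 19 trans-dihydroflavonol tetrabenzyl ether (both diastereomers)
Product: 20 5,7-bis(benzyloxy)-2-[4-(benzyloxy)-3-methoxyphenyl]-8-{(1R)-1-[4-(benzyloxy)-3,5-dimethoxyphenyl]ethyl}-3-hydroxy-4H-chromen-4-one
Conditions: I2, KOAc, AcOH, 100 °C
Reagents that add atoms: none
Why: Classical iodine/acetate dehydrogenation of a dihydroflavonol, in which the enol of the α-hydroxy ketone is iodinated at C3, HI is lost to give the 3,4-dione and this tautomerises to the aromatic 3-hydroxy-4-pyranone; KOAc buffers the HI so that the benzyl ethers should survive.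

Step 14
Reactants: 20 flavonol tetrabenzyl ether
Product: 21 3,5,7-trihydroxy-2-(4-hydroxy-3-methoxyphenyl)-8-[(1R)-1-(4-hydroxy-3,5-dimethoxyphenyl)ethyl]-4H-chromen-4-one (target)
Conditions: H2 (1 atm), Pd/C, EtOAc/MeOH, rt
Reagents that add atoms: none
Why: Hydrogenolysis of the four aryl benzyl ethers; the pyranone double bond of a flavonol and the diarylmethine C–C bonds are not reduced under these mild conditions, so the (R)-centre is retained.

**Compound list**

1 | phloroglucinol | Oc1cc(O)cc(O)c1 | starting material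
2 | 1,3,5-tris(methoxymethoxy)benzene | COCOc1cc(OCOC)cc(OCOC)c1 | intermediate
3 | acetosyringone | CC(=O)c1cc(OC)c(O)c(OC)c1 | starting material
4 | 1-[4-(benzyloxy)-3,5-dimethoxyphenyl]ethanone | CC(=O)c1cc(OC)c(OCc2ccccc2)c(OC)c1 | intermediate
5 | 2,4,6-tris(methoxymethoxy)phenyllithium | [Li]c1c(OCOC)cc(OCOC)cc1OCOC | intermediate (not isolated)
6 | racemic 1-[4-(benzyloxy)-3,5-dimethoxyphenyl]-1-[2,4,6-tris(methoxymethoxy)phenyl]ethanol | CC(O)(c1cc(OC)c(OCc2ccccc2)c(OC)c1)c1c(OCOC)cc(OCOC)cc1OCOC | intermediate
7 | 2-{1-[4-(benzyloxy)-3,5-dimethoxyphenyl]ethenyl}-1,3,5-tris(methoxymethoxy)benzene | C=C(c1cc(OC)c(OCc2ccccc2)c(OC)c1)c1c(OCOC)cc(OCOC)cc1OCOC | intermediate (not isolated)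
8 | 2-{1-[4-(benzyloxy)-3,5-dimethoxyphenyl]ethenyl}benzene-1,3,5-triol | C=C(c1cc(OC)c(OCc2ccccc2)c(OC)c1)c1c(O)cc(O)cc1O | intermediate
9 | 2-{(1R)-1-[4-(benzyloxy)-3,5-dimethoxyphenyl]ethyl}benzene-1,3,5-triol | Oc1cc(O)c([C@H](C)c2cc(OC)c(OCc3ccccc3)c(OC)c2)c(O)c1 | intermediate
10 | ketiminium chloride of 11 | CC(=[NH2+])c1c(O)cc(O)c([C@H](C)c2cc(OC)c(OCc3ccccc3)c(OC)c2)c1O.[Cl-] | intermediate (not isolated)
11 | 1-(3-{(1R)-1-[4-(benzyloxy)-3,5-dimethoxyphenyl]ethyl}-2,4,6-trihydroxyphenyl)ethanone | CC(=O)c1c(O)cc(O)c([C@H](C)c2cc(OC)c(OCc3ccccc3)c(OC)c2)c1O | intermediate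
12 | 1-(4,6-bis(benzyloxy)-3-{(1R)-1-[4-(benzyloxy)-3,5-dimethoxyphenyl]ethyl}-2-hydroxyphenyl)ethanone | CC(=O)c1c(OCc2ccccc2)cc(OCc2ccccc2)c([C@H](C)c2cc(OC)c(OCc3ccccc3)c(OC)c2)c1O | intermediate
13 | 1-(4,6-bis(benzyloxy)-3-{(1R)-1-[4-(benzyloxy)-3,5-dimethoxyphenyl]ethyl}-2-(methoxymethoxy)phenyl)ethanone | CC(=O)c1c(OCc2ccccc2)cc(OCc2ccccc2)c([C@H](C)c2cc(OC)c(OCc3ccccc3)c(OC)c2)c1OCOC | intermediate
14 | vanillin | COc1cc(C=O)ccc1O | starting material
15 | 4-(benzyloxy)-3-methoxybenzaldehyde | COc1cc(C=O)ccc1OCc1ccccc1 | intermediate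
16 | (E)-2'-O-MOM chalcone | O=C(/C=C/c1ccc(OCc2ccccc2)c(OC)c1)c1c(OCOC)c([C@H](C)c2cc(OC)c(OCc3ccccc3)c(OC)c2)c(OCc2ccccc2)cc1OCc1ccccc1 | intermediate
17 | 2'-O-MOM trans-chalcone epoxide, (2R,3S)-oxirane drawn, (2S,3R) also present | O=C([C@@H]1O[C@H]1c1ccc(OCc2ccccc2)c(OC)c1)c1c(OCOC)c([C@H](C)c2cc(OC)c(OCc3ccccc3)c(OC)c2)c(OCc2ccccc2)cc1OCc1ccccc1 | intermediate
18 | 2'-hydroxy trans-chalcone epoxide, (2R,3S)-oxirane drawn, (2S,3R) also present | O=C([C@@H]1O[C@H]1c1ccc(OCc2ccccc2)c(OC)c1)c1c(O)c([C@H](C)c2cc(OC)c(OCc3ccccc3)c(OC)c2)c(OCc2ccccc2)cc1OCc1ccccc1 | intermediate (not isolated)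
19 | trans-dihydroflavonol tetrabenzyl ether, (2R,3R) drawn, (2S,3S) also present | COc1cc([C@@H]2[C@H](C(=O)c3c(OCc4ccccc4)cc(OCc4ccccc4)c([C@H](C)c4cc(OC)c(OCc5ccccc5)c(OC)c4)c3O2)O)ccc1OCc1ccccc1 | intermediate
20 | flavonol tetrabenzyl ether | COc1cc(-c2oc3c([C@H](C)c4cc(OC)c(OCc5ccccc5)c(OC)c4)c(OCc4ccccc4)cc(OCc4ccccc4)c3c(=O)c2O)ccc1OCc1ccccc1 | intermediate
21 | 3,5,7-trihydroxy-2-(4-hydroxy-3-methoxyphenyl)-8-[(1R)-1-(4-hydroxy-3,5-dimethoxyphenyl)ethyl]-4H-chromen-4-one | COc1cc(-c2oc3c([C@H](C)c4cc(OC)c(O)c(OC)c4)c(O)cc(O)c3c(=O)c2O)ccc1O | target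

**Step count**

Total: 14 steps. Longest linear sequence: 12 steps (steps 1, 3–8 and 10–14 from phloroglucinol).

**Steps most likely to fail**

Step 5. Face discrimination may be poor or turnover slow, because the alkene is flanked by two ortho hydroxyls on a very electron-rich ring and the phenol–rhodium chelate must form on a strongly twisted styrene. The fallback replaces chelation control by steric control on the fully protected olefin. It sets out from 6: dehydration with PPTS in toluene at 40 °C stops at the tris-MOM diarylethene 7, which is isolated this time. Hydrogenation with a cationic iridium phosphine–oxazoline complex, [Ir(cod)(ThrePHOX)]BArF, under H2 (50 bar) in CH2Cl2 at rt relies on the catalyst telling the 2,6-disubstituted ring A from the ring that carries only meta and para substituents. It should give (R)-2-{1-[4-(benzyloxy)-3,5-dimethoxyphenyl]ethyl}-1,3,5-tris(methoxymethoxy)benzene F1. HCl (3 M aq) in THF/i-PrOH then removes the three MOM groups, and the fallback comes back to the route at 9.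

Step 12. The protonated epoxide may be opened at the benzylic carbon by methanol or chloride, or the benzylic cation may undergo a 1,2-shift, before the MOM group is lost and the phenol can attack. The fallback builds ring C as a flavone and oxidises C3 afterwards. It sets out from 16: HCl in MeOH/THF removes the MOM group to give the 2'-hydroxychalcone F2. Catalytic I2 in DMSO at 120 °C closes ring C by oxa-Michael addition and dehydrogenates it to the flavone tetrabenzyl ether F3. Dimethyldioxirane in acetone/CH2Cl2 at 0 °C epoxidises the C2=C3 bond to the flavone 2,3-epoxide F4 (not isolated), which catalytic p-TsOH isomerises to the 3-hydroxyflavone. The fallback comes back to the route at 20.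

Step 7. The second benzylation may fail to distinguish the two hydroxyls next to the acetyl group, or benzyl bromide may alkylate the free ring A carbon. The fallback fixes the 6'-O-benzyl group before the acetyl group is introduced. It sets out from 9: Mitsunobu etherification with BnOH, PPh3 and DIAD in THF at 0 °C should take the one hydroxyl that is not flanked by the 1-arylethyl group and give 5-(benzyloxy)-2-{(1R)-1-[4-(benzyloxy)-3,5-dimethoxyphenyl]ethyl}benzene-1,3-diol F5. Hoesch acylation (MeCN, ZnCl2, HCl, Et2O, 0 °C; then H2O, 90 °C) at either of the two equivalent ring CH positions passes through the ketiminium chloride F6 (not isolated). It gives 1-(6-(benzyloxy)-3-{(1R)-1-[4-(benzyloxy)-3,5-dimethoxyphenyl]ethyl}-2,4-dihydroxyphenyl)ethanone F7, in which the place of the benzyl ether is fixed by symmetry. BnBr (1 equiv) with K2CO3 in acetone then benzylates only the non-chelated 4-hydroxyl, and the fallback comes back to the route at 12.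

**Further compounds**

F1 | step 5 | (R)-2-{1-[4-(benzyloxy)-3,5-dimethoxyphenyl]ethyl}-1,3,5-tris(methoxymethoxy)benzene | COCOc1cc(OCOC)c([C@H](C)c2cc(OC)c(OCc3ccccc3)c(OC)c2)c(OCOC)c1
F2 | step 12 | (E)-2'-hydroxychalcone corresponding to 16 | O=C(/C=C/c1ccc(OCc2ccccc2)c(OC)c1)c1c(O)c([C@H](C)c2cc(OC)c(OCc3ccccc3)c(OC)c2)c(OCc2ccccc2)cc1OCc1ccccc1
F3 | step 12 | 5,7-bis(benzyloxy)-2-[4-(benzyloxy)-3-methoxyphenyl]-8-{(1R)-1-[4-(benzyloxy)-3,5-dimethoxyphenyl]ethyl}-4H-chromen-4-one | COc1cc(-c2cc(=O)c3c(OCc4ccccc4)cc(OCc4ccccc4)c([C@H](C)c4cc(OC)c(OCc5ccccc5)c(OC)c4)c3o2)ccc1OCc1ccccc1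
F4 | step 12 | 2,3-epoxide of flavone F3 (mixture of diastereomers at the oxirane) | COc1cc(C23OC2C(=O)c2c(OCc4ccccc4)cc(OCc4ccccc4)c([C@H](C)c4cc(OC)c(OCc5ccccc5)c(OC)c4)c2O3)ccc1OCc1ccccc1
F5 | step 7 | 5-(benzyloxy)-2-{(1R)-1-[4-(benzyloxy)-3,5-dimethoxyphenyl]ethyl}benzene-1,3-diol | Oc1cc(OCc2ccccc2)cc(O)c1[C@H](C)c1cc(OC)c(OCc2ccccc2)c(OC)c1
F6 | step 7 | ketiminium chloride of F7 | CC(=[NH2+])c1c(O)c([C@H](C)c2cc(OC)c(OCc3ccccc3)c(OC)c2)c(O)cc1OCc1ccccc1.[Cl-]
F7 | step 7 | 1-(6-(benzyloxy)-3-{(1R)-1-[4-(benzyloxy)-3,5-dimethoxyphenyl]ethyl}-2,4-dihydroxyphenyl)ethanone | CC(=O)c1c(O)c([C@H](C)c2cc(OC)c(OCc3ccccc3)c(OC)c2)c(O)cc1OCc1ccccc1
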